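**Retrosynthetic overview**
1. 40 is cut at C6–C7. The ten-membered carbocycle (C1–C10) is closed last, by an intramolecular γ-chloroallyl chromium addition within seco compound 38. This gives 40 directly, setting C6–Cl, C7–O, C5=C16 and both stereocentres in one operation.
2. Enabling feature: the triad C5(=C16H2)–C6HCl–C7H–O is the retron of a γ-chloroallylmetal/aldehyde addition. C7 belongs both to the ten-membered ring and to the γ-lactone ring (O–C7–C8–C17–C19), so the aldehyde can be stored as the lactol of the already closed lactone.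
3. 38 comes from ring A aldehyde 28 and the malate-derived dioxolanone 14 (C8–C9 bond). C8 and C17 come from the chiral pool and C9 from a chelate-controlled reduction.
4. 28 comes from keto aldehyde 21 and Grignard reagent 22 (C2–C3 bond; C2 by chelate addition, C14 by directed reduction). 21 comes from geraniol by asymmetric epoxidation and a titanocene radical cyclisation that builds ring A with C1, C10 and the C11=C20 methylene.
5. Order of ring formation: cyclohexane (step 12), γ-lactone at the lactol level (step 24), oxirane (step 25), ten-membered ring (step 26).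

Key step: step 26

Remark: briarane numbering is used for all intermediates (C1 quaternary fusion carbon, C2–C9 around the large ring, C10 fusion CH, C11–C14 cyclohexane, C15 = 1-CH3, C16 = 5-methylene, C17/C19 lactone carbons, C18 = 17-CH3, C20 = oxirane CH2); β is the face of C15; lactols 37–39 are taken as C7 anomer mixtures and drawn without a C7 descriptor.

**Fragment 1 (C3–C6, C16)**

Step 1
Reactants: 1 prop-2-yn-1-ol; 2 allylmagnesium bromide
Product: 4 (Z)-2-(chloromethylidene)pent-4-en-1-ol, via alkenylmagnesium alkoxide chelate 3 (not isolated)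
Conditions: 2 (2.5 equiv), CuI (5 mol%), Et2O, 0 to 25 °C; NCS, THF, −30 °C; aq NH4Cl
Reagents that add atoms: N-chlorosuccinimide O=C1CCC(=O)N1Cl
Why: Alkoxide-directed anti carbomagnesiation of a propargylic alcohol puts allyl on the inner and Mg on the terminal alkyne carbon inside a five-membered chelate, and electrophilic chlorination with retention fixes Cl cis to CH2OH.

Step 2
Reactants: 4 (Z)-2-(chloromethylidene)pent-4-en-1-ol
Product: 5 TBS ether of 4
Conditions: TBSCl, imidazole, DMF, 25 °C
Reagents that add atoms: tert-butyldimethylsilyl chloride CC(C)(C)[Si](C)(C)Cl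
Why: Standard silylation of a primary alcohol, giving a group that tolerates the later Grignard formation.

Step 3
Reactants: 5 TBS ether of 4
Product: 7 (Z)-4-chloro-3-[(tert-butyldimethylsilyloxy)methyl]but-3-en-1-ol, via β,γ-unsaturated aldehyde 6 (not isolated)
Conditions: O3 (1 equiv, metered), CH2Cl2–MeOH, −78 °C; NaBH4, −78 to 0 °C
Reagents that add atoms: ozone [O-][O+]=O
Why: Ozonolysis with reductive work-up; the terminal vinyl group reacts far faster than the alkene that carries a vinylic chlorine and an allylic oxygen, and in situ reduction prevents conjugation of the aldehyde.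

Step 4
Reactants: 7 (Z)-4-chloro-3-[(tert-butyldimethylsilyloxy)methyl]but-3-en-1-ol
Product: 8 (Z)-4-bromo-2-(chloromethylidene)butyl TBS ether
Conditions: CBr4, PPh3, CH2Cl2, 0 °C
Reagents that add atoms: carbon tetrabromide BrC(Br)(Br)Br
Why: Appel bromination of an unhindered primary alcohol under neutral conditions.

**Fragment 2 (C7, C8, C17–C19)**

Step 5
Reactants: 9 diethyl (S)-malate
Product: 11 diethyl (2S,3R)-3-methylmalate, via dilithio alkoxide enolate 10 (not isolated)
Conditions: LDA (2.2 equiv), THF, −78 to −20 °C; MeI, −78 °C; AcOH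
Reagents that add atoms: iodomethane CI
Why: Frater–Seebach alkylation; the chelated alkoxide enolate is methylated anti to the C8 oxygen and sets C17 as in 40.

Step 6
Reactants: 11 diethyl (2S,3R)-3-methylmalate
Product: 12 (2S,3R)-3-methylmalic acid
Conditions: KOH, EtOH–H2O, 25 °C; HCl
Reagents that add atoms: potassium hydroxide [K+].[OH-]
Why: Plain saponification; at room temperature neither stereocentre should epimerise.

Step 7
Reactants: 12 (2S,3R)-3-methylmalic acid
Product: 13 (2R)-2-[(2S,4S)-2-tert-butyl-5-oxo-1,3-dioxolan-4-yl]propanoic acid (cis acetal)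
Conditions: t-BuCHO, TsOH (cat.), H2SO4 (cat.), pentane, reflux, Dean–Stark; recrystallisation
Reagents that add atoms: pivalaldehyde CC(C)(C)C=O
Why: Acid-catalysed acetalisation of the α-hydroxy acid unit gives the five-membered dioxolanone, and the thermodynamically preferred cis acetal stores the C8 chirality in the new acetal centre (self-regeneration of stereocentres).

Step 8
Reactants: 13 dioxolanone acid
Product: 14 tert-butyl (2R)-2-[(2S,4S)-2-tert-butyl-5-oxo-1,3-dioxolan-4-yl]propanoate
Conditions: tert-butyl 2,2,2-trichloroacetimidate, BF3·OEt2 (cat.), CH2Cl2–cyclohexane, 25 °C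
Reagents that add atoms: tert-butyl 2,2,2-trichloroacetimidate CC(C)(C)OC(=N)C(Cl)(Cl)Cl
Why: Imidate tert-butylation of a carboxylic acid; the bulky C19 ester later resists attack by the C9 and C7 hydroxyl groups.

**Main line**

Step 9
Reactants: 15 geraniol
Product: 16 geranyl TBS ether
Conditions: TBSCl, imidazole, CH2Cl2, 25 °C
Reagents that add atoms: tert-butyldimethylsilyl chloride CC(C)(C)[Si](C)(C)Cl
Why: Standard silylation; C9–O carries the same group as C16–O so that both can be released together in step 17.

Step 10
Reactants: 16 geranyl TBS ether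
Product: 18 (2E,6E)-8-hydroxygeranyl TBS ether, via over-oxidised enal 17 (not isolated)
Conditions: SeO2 (10 mol%), t-BuOOH, salicylic acid (cat.), CH2Cl2, 0 to 25 °C; NaBH4, MeOH, 0 °C
Reagents that add atoms: tert-butyl hydroperoxide CC(C)(C)OO
Why: Riley allylic oxidation (ene reaction then [2,3]-shift) attacks the E-methyl group of the electron-richer terminal alkene, the C10=C11 alkene being deactivated by its allylic silyloxy group, and borohydride returns any enal to the alcohol.

Step 11
Reactants: 18 (2E,6E)-8-hydroxygeranyl TBS ether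
Product: 19 (2R,3R)-epoxy alcohol (C1–C14 oxirane)
Conditions: Ti(OiPr)4 (10 mol%), D-(−)-diethyl tartrate (12 mol%), t-BuOOH, 4 Å MS, CH2Cl2, −20 °C
Reagents that add atoms: tert-butyl hydroperoxide CC(C)(C)OO
Why: Sharpless asymmetric epoxidation touches only the allylic-alcohol alkene, and D-(−)-tartrate gives the (2R,3R)-oxirane whose C14–O centre later relays to C1 and C10.

Step 12
Reactants: 19 (2R,3R)-epoxy alcohol
Product: 20 ring A diol [C1: β-axial CH3 and α-equatorial CH2OH; 14β-equatorial OH (14-epi); C10: β-equatorial CH2OTBS; exocyclic C11=C20]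
Conditions: Cp2TiCl2 (3 equiv), Mn dust (8 equiv), degassed THF, 25 °C; 1 M HCl
Reagents that add atoms: none
Why: Titanocene-mediated reductive epoxide opening (Nugent–RajanBabu type) gives the tertiary C1 radical; 6-endo closure onto C10 through a chair with C14–O[Ti], C2 and C9 equatorial and C15 axial sets C1 and C10 from C14; and capture of the C11 radical by a second Cp2TiCl followed by β-hydride elimination gives the exocyclic alkene.

Step 13
Reactants: 20 ring A diol
Product: 21 β-keto aldehyde (C2 aldehyde and C14 ketone on quaternary C1)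
Conditions: (COCl)2, DMSO, CH2Cl2, −78 °C; Et3N, −78 to −20 °C
Reagents that add atoms: none
Why: Double Swern oxidation; C1 is quaternary so the 1,3-dicarbonyl cannot enolise between the carbonyls, and the wrong C14 centre is erased after it has done its relay.

Step 14
Reactants: 21 β-keto aldehyde; 8 (Z)-bromide
Product: 23 β-hydroxy ketone (C2 configured as in 40), via Grignard reagent 22 (not isolated)
Conditions: 8, Mg, THF, 35 °C; 21, THF, −78 °C; sat. NH4Cl at −78 °C
Reagents that add atoms: none
Why: Cram-chelate Grignard addition; Mg bridges the C2 and C14 carbonyl oxygens and the nucleophile enters the more reactive aldehyde from the face of the small C15 methyl, anti to C10, while a cold quench suppresses retro-aldol cleavage.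

Step 15
Reactants: 23 β-hydroxy ketone
Product: 24 1,3-anti diol (2-OH and axial 14α-OH as in 40)
Conditions: Me4NBH(OAc)3, MeCN–AcOH, −30 °C
Reagents that add atoms: none
Why: Evans–Saksena reduction; the acetoxyborohydride bound to O2 delivers hydride intramolecularly to C14 and gives the 1,3-anti diol, which is the C2/C14 relationship of 40.

Step 16
Reactants: 24 1,3-anti diol
Product: 25 2,14-diacetate
Conditions: Ac2O, Et3N, DMAP, CH2Cl2, 25 °C
Reagents that add atoms: acetic anhydride CC(=O)OC(C)=O
Why: DMAP-catalysed acetylation installs two of the three final acetates at a stage after which no strong base or ester-reducing hydride is used.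

Step 17
Reactants: 25 2,14-diacetate
Product: 26 diol (allylic C16–OH and primary C9–OH)
Conditions: HF·pyridine, pyridine, THF, 0 to 25 °C
Reagents that add atoms: none
Why: Fluoride cleavage of both primary silyl ethers; acetates, vinyl chloride and the exocyclic alkene tolerate buffered HF.

Step 18
Reactants: 26 diol
Product: 28 ring A aldehyde with (Z)-γ-chloroallyl chloride arm, via C9 alkoxysulfonium chloride 27 (not isolated)
Conditions: NCS, Me2S, CH2Cl2, −25 to 0 °C, 2 h; Et3N, −40 °C
Reagents that add atoms: N-chlorosuccinimide O=C1CCC(=O)N1Cl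
Why: The Corey–Kim reagent forms both alkoxysulfonium salts; chloride displaces the allylic one (Corey–Kim allylic chlorination), whereas the β-branched C9 salt waits for Et3N and collapses to the aldehyde (Corey–Kim oxidation).

Step 19
Reactants: 28 ring A aldehyde; 14 dioxolanone tert-butyl ester
Product: 30 aldol adduct (C8 as in 40; carbinol C9 drawn as the expected 9-epimer), via lithium enolate 29 (not isolated)
Conditions: 14, LDA, THF, −78 °C; 28, −78 °C; sat. NH4Cl at −78 °C
Reagents that add atoms: none
Why: Aldol addition under self-regeneration of stereocentres; the enolate is attacked anti to the tert-butyl group so that C9 replaces H at C8 with retention, and the carbinol centre (Felkin and Zimmerman–Traxler bias both favour 9-epi) is erased in step 20.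

Step 20
Reactants: 30 aldol adduct
Product: 31 C9 ketone
Conditions: Dess–Martin periodinane, NaHCO3, CH2Cl2, 25 °C
Reagents that add atoms: none
Why: Neutral Dess–Martin oxidation of a hindered secondary alcohol; C8 is quaternary, and buffered conditions keep C10 and the β,γ-alkene in place.

Step 21
Reactants: 31 C9 ketone
Product: 33 triol (9-OH as in 40; free 8-OH; C7H2OH), via hydroxy dioxolanone 32 (not isolated)
Conditions: Zn(BH4)2, Et2O, −30 °C; NaBH4, EtOH, 0 to 25 °C; aq NH4Cl
Reagents that add atoms: none
Why: Chelation-controlled reduction sets C9, since Zn bridges O9 and ring oxygen O8 and hydride enters from the flat C7 side, which is also the Felkin face with respect to C10; borohydride then reduces the activated acetal-ester carbonyl and the aldehydes it releases, while hindered acetates and the tert-butyl ester stay.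

Step 22
Reactants: 33 triol
Product: 34 α-hydroxy aldehyde (C7 aldehyde)
Conditions: TEMPO (10 mol%), PhI(OAc)2, CH2Cl2, 25 °C
Reagents that add atoms: none
Why: Oxoammonium oxidation is selective for the primary alcohol over the hindered secondary C9 and tertiary C8 hydroxyl groups, and C8 bears no hydrogen so the aldehyde cannot epimerise.

Step 23
Reactants: 34 α-hydroxy aldehyde
Product: 35 2,9,14-triacetate aldehyde
Conditions: Ac2O, pyridine, DMAP (cat.), 25 °C
Reagents that add atoms: acetic anhydride CC(=O)OC(C)=O
Why: Acetylation of the only remaining secondary alcohol; the tertiary 8-OH is left free, and C9–O is capped before the C19 acid is released so that it cannot lactonise the wrong way.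

Step 24
Reactants: 35 2,9,14-triacetate aldehyde
Product: 37 lactol lactone (5-hydroxy-γ-lactone O–C7–C8–C17–C19) with exocyclic C11=C20, via bis(trimethylsilyl) derivative 36 (not isolated)
Conditions: TMSOTf, 2,6-lutidine, CH2Cl2, 0 °C; 5% aq citric acid–THF, 25 °C
Reagents that add atoms: none
Why: Silyl triflate cleavage of the tert-butyl ester is non-protic so the exocyclic alkene does not migrate, and after mild hydrolysis the γ-aldehydo acid closes spontaneously (5-exo-trig) to its pseudo-acid, which is the lactone ring of 40 at the lactol level.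

Step 25
Reactants: 37 lactol lactone
Product: 38 seco compound with 11,20-α-oxirane (C11 as in 40)
Conditions: mCPBA, NaHCO3, CH2Cl2, 0 °C
Reagents that add atoms: 3-chloroperoxybenzoic acid OOC(=O)c1cccc(Cl)c1
Why: Prilezhaev epoxidation; only the electron-rich C11=C20 alkene reacts because C5=C6 carries a vinylic and an allylic chlorine, and the axial C15 methyl blocks the β face so oxygen arrives from the α (equatorial) side.

Step 26
Reactants: 38 seco compound
Product: 40 CNP0104093.1, via γ-chloroallyl chromium species 39 (not isolated)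
Conditions: CrCl2 (3.5 equiv), NaI (0.2 equiv), THF–DMF 5:1, 38 added over 12 h to 1 mM, 25 °C; aq sodium citrate pH 4
Reagents that add atoms: none
Why: Proposed new method: divalent chromium reduces the primary allylic C16–halide (iodide relay) in two one-electron steps to a γ-chloroallyl species of trivalent chromium, which equilibrates by 1,3-metal shift to the isomer with Cl trans to CH2Cr and adds through C6 (SE2′) to the C7 aldehyde that lactol 38 exposes by ring–chain tautomerism, whereupon the C7 alkoxide returns to C19 and restores the γ-lactone with loss of the former lactol oxygen. The closest known reaction types are Nozaki–Hiyama–Kishi allylation macrocyclisations that close ten-membered germacrane rings from ω-formyl allylic halides in the presence of epoxides, intermolecular additions of γ-chloroallyl chromium reagents made from 1,3-dihalopropenes, and Barbier allylations of 5-hydroxyfuranone pseudo-acids to γ-allyl lactones; their combination in one ring closure has not been shown. The ten-membered ring closes by intramolecular carbonyl addition forming C6–C7, exo to the C7=O bond and with allyl transposition that leaves C5=C16 exocyclic, while cyclohexane, oxirane and lactone are already present in 38. C6 is controlled by the six-membered chair transition state of the Cl-trans allyl chromium (anti chlorohydrin), and C7 by polar Felkin–Anh attack anti to the C8–O bond with C9 as the medium and C17 as the small group. The step needs electron transfer to the primary allylic halide only, which the limited CrCl2 charge, catalytic iodide and the slower reduction of the hindered secondary C6–Cl, the vinyl chloride, the oxirane and the acetates should secure. It also needs closure over oligomerisation, which high dilution, the gauche trans-diequatorial C2 and C9 arms on ring A and the fully substituted C1 and C8 should favour.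

**Compound list**
1 | prop-2-yn-1-ol | C#CCO | starting material
2 | allylmagnesium bromide | C=CC[Mg]Br | starting material
3 | alkenylmagnesium alkoxide chelate | C=CCC1=C[Mg]OC1 | intermediate
4 | (Z)-2-(chloromethylidene)pent-4-en-1-ol | OC/C(=C\Cl)CC=C | intermediate
5 | TBS ether of 4 | CC(C)(C)[Si](C)(C)OC/C(=C\Cl)CC=C | intermediate
6 | (Z)-4-chloro-3-[(TBSO)methyl]but-3-enal | CC(C)(C)[Si](C)(C)OC/C(=C\Cl)CC=O | intermediate
7 | (Z)-4-chloro-3-[(TBSO)methyl]but-3-en-1-ol | CC(C)(C)[Si](C)(C)OC/C(=C\Cl)CCO | intermediate
8 | (Z)-4-bromo-2-(chloromethylidene)butyl TBS ether | CC(C)(C)[Si](C)(C)OC/C(=C\Cl)CCBr | intermediate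
9 | diethyl (S)-malate | CCOC(=O)C[C@H](O)C(=O)OCC | starting material
10 | dilithio alkoxide enolate of 9 | [Li+].[Li+].CCOC(=O)[C@@H]([O-])C=C([O-])OCC | intermediate
11 | diethyl (2S,3R)-3-methylmalate | CCOC(=O)[C@@H](O)[C@@H](C)C(=O)OCC | intermediate
12 | (2S,3R)-3-methylmalic acid | OC(=O)[C@@H](O)[C@@H](C)C(=O)O | intermediate
13 | (2R)-2-[(2S,4S)-2-tert-butyl-5-oxo-1,3-dioxolan-4-yl]propanoic acid | O=C1O[C@@H](C(C)(C)C)O[C@H]1[C@@H](C)C(=O)O | intermediate
14 | tert-butyl ester of 13 | O=C1O[C@@H](C(C)(C)C)O[C@H]1[C@@H](C)C(=O)OC(C)(C)C | intermediate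
15 | geraniol | CC(C)=CCC/C(C)=C/CO | starting material
16 | geranyl TBS ether | CC(C)=CCC/C(C)=C/CO[Si](C)(C)C(C)(C)C | intermediate
17 | (2E,6E)-8-oxogeranyl TBS ether | O=C/C(C)=C/CC/C(C)=C/CO[Si](C)(C)C(C)(C)C | intermediate
18 | (2E,6E)-8-hydroxygeranyl TBS ether | OC/C(C)=C/CC/C(C)=C/CO[Si](C)(C)C(C)(C)C | intermediate
19 | (2R,3R)-epoxy alcohol | OC[C@@]1(C)O[C@@H]1CC/C(C)=C/CO[Si](C)(C)C(C)(C)C | intermediate
20 | ring A diol (14-epi) | OC[C@@]1(C)[C@H](O)CCC(=C)[C@@H]1CO[Si](C)(C)C(C)(C)C | intermediate
21 | β-keto aldehyde | O=C[C@@]1(C)C(=O)CCC(=C)[C@@H]1CO[Si](C)(C)C(C)(C)C | intermediate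
22 | Grignard reagent from 8 | CC(C)(C)[Si](C)(C)OC/C(=C\Cl)CC[Mg]Br | intermediate
23 | β-hydroxy ketone | CC(C)(C)[Si](C)(C)OC/C(=C\Cl)CC[C@H](O)[C@@]1(C)C(=O)CCC(=C)[C@@H]1CO[Si](C)(C)C(C)(C)C | intermediate
24 | 1,3-anti diol | CC(C)(C)[Si](C)(C)OC/C(=C\Cl)CC[C@H](O)[C@@]1(C)[C@@H](O)CCC(=C)[C@@H]1CO[Si](C)(C)C(C)(C)C | intermediate
25 | 2,14-diacetate | CC(C)(C)[Si](C)(C)OC/C(=C\Cl)CC[C@H](OC(C)=O)[C@@]1(C)[C@@H](OC(C)=O)CCC(=C)[C@@H]1CO[Si](C)(C)C(C)(C)C | intermediate
26 | C9,C16 diol | OC/C(=C\Cl)CC[C@H](OC(C)=O)[C@@]1(C)[C@@H](OC(C)=O)CCC(=C)[C@@H]1CO | intermediate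
27 | C9 alkoxysulfonium chloride | ClC/C(=C\Cl)CC[C@H](OC(C)=O)[C@@]1(C)[C@@H](OC(C)=O)CCC(=C)[C@@H]1CO[S+](C)C.[Cl-] | intermediate
28 | ring A aldehyde | ClC/C(=C\Cl)CC[C@H](OC(C)=O)[C@@]1(C)[C@@H](OC(C)=O)CCC(=C)[C@@H]1C=O | intermediate
29 | lithium enolate of 14 | [Li+].[O-]C1=C([C@@H](C)C(=O)OC(C)(C)C)O[C@H](C(C)(C)C)O1 | intermediate
30 | aldol adduct (9-epi) | ClC/C(=C\Cl)CC[C@H](OC(C)=O)[C@@]1(C)[C@@H](OC(C)=O)CCC(=C)[C@@H]1[C@@H](O)[C@]2(O[C@H](C(C)(C)C)OC2=O)[C@@H](C)C(=O)OC(C)(C)C | intermediate
31 | C9 ketone | ClC/C(=C\Cl)CC[C@H](OC(C)=O)[C@@]1(C)[C@@H](OC(C)=O)CCC(=C)[C@@H]1C(=O)[C@]2(O[C@H](C(C)(C)C)OC2=O)[C@@H](C)C(=O)OC(C)(C)C | intermediate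
32 | hydroxy dioxolanone (C9 as in 40) | ClC/C(=C\Cl)CC[C@H](OC(C)=O)[C@@]1(C)[C@@H](OC(C)=O)CCC(=C)[C@@H]1[C@H](O)[C@]2(O[C@H](C(C)(C)C)OC2=O)[C@@H](C)C(=O)OC(C)(C)C | intermediate
33 | C7,C8,C9 triol | ClC/C(=C\Cl)CC[C@H](OC(C)=O)[C@@]1(C)[C@@H](OC(C)=O)CCC(=C)[C@@H]1[C@H](O)[C@](CO)(O)[C@@H](C)C(=O)OC(C)(C)C | intermediate
34 | α-hydroxy aldehyde | ClC/C(=C\Cl)CC[C@H](OC(C)=O)[C@@]1(C)[C@@H](OC(C)=O)CCC(=C)[C@@H]1[C@H](O)[C@](C=O)(O)[C@@H](C)C(=O)OC(C)(C)C | intermediate
35 | 2,9,14-triacetate aldehyde | ClC/C(=C\Cl)CC[C@H](OC(C)=O)[C@@]1(C)[C@@H](OC(C)=O)CCC(=C)[C@@H]1[C@H](OC(C)=O)[C@](C=O)(O)[C@@H](C)C(=O)OC(C)(C)C | intermediate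
36 | bis(trimethylsilyl) derivative | ClC/C(=C\Cl)CC[C@H](OC(C)=O)[C@@]1(C)[C@@H](OC(C)=O)CCC(=C)[C@@H]1[C@H](OC(C)=O)[C@](C=O)(O[Si](C)(C)C)[C@@H](C)C(=O)O[Si](C)(C)C | intermediate
37 | lactol lactone with C11=C20 | ClC/C(=C\Cl)CC[C@H](OC(C)=O)[C@@]1(C)[C@@H](OC(C)=O)CCC(=C)[C@@H]1[C@H](OC(C)=O)[C@]2(O)[C@@H](C)C(=O)OC2O | intermediate
38 | seco compound (oxirane, lactol lactone, γ-chloroallyl chloride) | ClC/C(=C\Cl)CC[C@H](OC(C)=O)[C@@]1(C)[C@@H](OC(C)=O)CC[C@]2(CO2)[C@@H]1[C@H](OC(C)=O)[C@]2(O)[C@@H](C)C(=O)OC2O | intermediate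
39 | γ-chloroallyl chromium species | Cl[Cr](Cl)C/C(=C/Cl)CC[C@H](OC(C)=O)[C@@]1(C)[C@@H](OC(C)=O)CC[C@]2(CO2)[C@@H]1[C@H](OC(C)=O)[C@]2(O)[C@@H](C)C(=O)OC2O | intermediate
40 | CNP0104093.1 | C=C1CC[C@H](OC(C)=O)[C@@]2(C)[C@@H](OC(C)=O)CC[C@]3(CO3)[C@@H]2[C@H](OC(C)=O)[C@]2(O)[C@@H](C)C(=O)O[C@H]2[C@H]1Cl | target

**Step count**
- Total: 26 steps.
- Longest linear sequence: 18 steps (steps 9–26, from geraniol).
- Fragments 8 and 14 take four steps each and enter at steps 14 and 19.

**The three steps most likely to fail**

1. **Step 26.**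
   - What may go wrong: oligomerisation or protonolysis may outrun the slow ten-membered closure. The newly formed secondary allylic chloride may be reduced further and eliminated. Facial selectivity at C7 may be poor.
   - Fallback: it sets out from 38 and returns at 40 without any reducing metal. A Miyaura-type borylation of the allylic chloride (B2pin2, Pd2(dba)3, toluene) gives the γ-chloroallyl pinacol boronate F1. Equilibration of the π-allyl complex of divalent palladium should place Cl trans to CH2B.
   - Warming dilute F1 then lets the lactol react through its aldehyde form in a closed-chair intramolecular allylboration, which is stereospecific for the anti chlorohydrin. An aqueous buffer work-up gives 40.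

2. **Step 12.**
   - What may go wrong: the oxygen β to the C1 radical may be lost through an organotitanium species (deoxygenation). The planar C1 radical may discriminate poorly between CH3 and CH2O[Ti]. Premature hydrogen transfer may occur.
   - Fallback: it changes the substrate, sets out from 19 and returns at 20. Acetylation (Ac2O, pyridine) gives the epoxy acetate F2, in which no titanium alkoxide sits next to the radical and the larger acetoxymethyl group takes the equatorial site.
   - The titanocene cyclisation then gives the monoacetate F3, and methanolysis (K2CO3, MeOH) gives 20.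

3. **Step 19.**
   - What may go wrong: addition between a tetrasubstituted enolate and a neopentyl-type aldehyde may be slow. The enolate may decompose, or retro-aldol cleavage may occur on work-up.
   - Fallback: it replaces aldol plus oxidation by an acylation, sets out from 28 and returns at 31, skipping 30 and step 20. Pinnick oxidation (NaClO2, NaH2PO4, 2-methylbut-2-ene) gives the carboxylic acid F4.
   - The Ghosez reagent gives the acid chloride F5 under neutral conditions, and C-acylation of enolate 29 at −78 °C gives ketone 31 irreversibly.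

Further compounds
F1 | step 26 | γ-chloroallyl pinacol boronate of 38 | CC1(C)OB(C/C(=C/Cl)CC[C@H](OC(C)=O)[C@@]2(C)[C@@H](OC(C)=O)CC[C@]3(CO3)[C@@H]2[C@H](OC(C)=O)[C@]3(O)[C@@H](C)C(=O)OC3O)OC1(C)C
F2 | step 12 | epoxy acetate of 19 | CC(=O)OC[C@@]1(C)O[C@@H]1CC/C(C)=C/CO[Si](C)(C)C(C)(C)C
F3 | step 12 | ring A monoacetate | CC(=O)OC[C@@]1(C)[C@H](O)CCC(=C)[C@@H]1CO[Si](C)(C)C(C)(C)C
F4 | step 19 | ring A carboxylic acid | ClC/C(=C\Cl)CC[C@H](OC(C)=O)[C@@]1(C)[C@@H](OC(C)=O)CCC(=C)[C@@H]1C(=O)O
F5 | step 19 | ring A acid chloride | ClC/C(=C\Cl)CC[C@H](OC(C)=O)[C@@]1(C)[C@@H](OC(C)=O)CCC(=C)[C@@H]1C(=O)Cl
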